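The route rests on disconnecting C2=C3 of the cyclohexenone. The precursor is a meso 4,11-diacetyl bicyclo[4.1.1]octenone in which a mirror plane through C5, the C6–C9 bridge and C10 makes the two acetyl groups on the cyclobutane C4–C5–C11–C10 enantiotopic. One amine-catalysed aldol condensation picks one of them as the nucleophile, closes the six-membered ring C1–C2–C3–C4–C10–C11 and fixes C4, C5, C10 and C11 together, while C4/C11 epimers funnel through the same closure. The precursor carries its ketone at C7 and its alkene at C8=C9, so that the later C7 carbinol steers osmylation to the 7,8-trans-8,9-cis triol without an inversion.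

Key step: step 18

Remark: longipinane numbers are used for positions (C1 ketone, C2=C3 with the C3 methyl, cyclobutane C4–C5–C11–C10, C6 gem-dimethyl, C7–C9 bridge, C10 methyl); the side of the C6–C9 bridge turned toward C4 is the C4 face, the other the C11 face. Compounds 5–25 are racemic; before step 18 the labels C4 (carbon from the conjugate addition) and C11 (carbon from the aldol addition) only tell the two cyclobutane corners apart, and the configurations at these two carbons and at carbinol carbons that are later oxidised or substituted are left open in the SMILES, because step 18 equilibrates C4 and C11.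

Step 1
Reactants: 1 dimedone (5,5-dimethylcyclohexane-1,3-dione)
Product: 2 2,5,5-trimethylcyclohexane-1,3-dione
Conditions: MeI, NaOH, H2O/MeOH, 65 °C
Reagents that add atoms: iodomethane, CI
Why: C-alkylation of the doubly stabilised dione enolate (enolate alkylation) puts the future C10 methyl group on the carbon between the two carbonyls.

Step 2
Reactants: 2 2,5,5-trimethylcyclohexane-1,3-dione
Product: 3 3-isobutoxy-2,5,5-trimethylcyclohex-2-en-1-one
Conditions: i-BuOH, TsOH (cat.), toluene, reflux, Dean–Stark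
Reagents that add atoms: 2-methylpropan-1-ol, CC(C)CO
Why: Acid-catalysed enol etherification of the symmetric dione (vinylogous ester formation) with azeotropic removal of water can give only this one product.

Step 3
Reactants: 3 3-isobutoxy-2,5,5-trimethylcyclohex-2-en-1-one; 4 3-(trimethylsilyl)prop-2-ynal
Product: 5 6-[1-hydroxy-3-(trimethylsilyl)prop-2-yn-1-yl]-3-isobutoxy-2,5,5-trimethylcyclohex-2-en-1-one
Conditions: LiN(i-Pr)2, THF, −78 °C; then 4; aq. NH4Cl, −78 °C
Reagents that add atoms: none
Why: Kinetic deprotonation of the vinylogous ester at the CH2 beside the carbonyl and aldol addition to the ynal join the future C11 to the future C5, and both new stereocentres are left as mixtures because C11 is substituted in step 9 and equilibrated in step 18.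

Step 4
Reactants: 5 6-[1-hydroxy-3-(trimethylsilyl)prop-2-yn-1-yl]-3-isobutoxy-2,5,5-trimethylcyclohex-2-en-1-one
Product: 6 6-[1-(tert-butyldimethylsilyloxy)-3-(trimethylsilyl)prop-2-yn-1-yl]-3-isobutoxy-2,5,5-trimethylcyclohex-2-en-1-one
Conditions: TBSCl, imidazole, 4-(dimethylamino)pyridine (cat.), DMF, rt
Reagents that add atoms: tert-butyldimethylsilyl chloride, CC(C)(C)[Si](C)(C)Cl
Why: Silyl ether formation protects the aldol hydroxyl against retro-aldol cleavage and against the hydride and organometallic steps that follow.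

Step 5
Reactants: 6 6-[1-(tert-butyldimethylsilyloxy)-3-(trimethylsilyl)prop-2-yn-1-yl]-3-isobutoxy-2,5,5-trimethylcyclohex-2-en-1-one
Product: 8 4-[1-(tert-butyldimethylsilyloxy)-3-(trimethylsilyl)prop-2-yn-1-yl]-2,5,5-trimethylcyclohex-2-en-1-one, via allylic alcohol 7 (not isolated)
Conditions: i-Bu2AlH, toluene, −78 °C; then 1 M HCl, THF, 0 °C
Reagents that add atoms: water, O
Why: Stork–Danheiser transposition, that is 1,2-reduction of the vinylogous ester carbonyl and acid hydrolysis of the enol ether with allylic shift, moves the carbonyl to C9 and gives the C10=C4 enone.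

Step 6
Reactants: 8 4-[1-(tert-butyldimethylsilyloxy)-3-(trimethylsilyl)prop-2-yn-1-yl]-2,5,5-trimethylcyclohex-2-en-1-one; 9 isopropenylmagnesium bromide
Product: 11 4-[1-(tert-butyldimethylsilyloxy)-3-(trimethylsilyl)prop-2-yn-1-yl]-3-isopropenyl-2,5,5-trimethylcyclohex-1-en-1-yl acetate, via magnesium enolate 10 (not isolated)
Conditions: 9, CuBr·SMe2 (20 mol %), THF, −40 °C; then Ac2O, −40 to 0 °C
Reagents that add atoms: acetic anhydride, CC(=O)OC(C)=O
Why: Copper-catalysed conjugate addition of the alkenyl Grignard reagent puts the masked acetyl group on C4 anti to the C5 side chain (substrate control, a configuration that step 18 corrects by equilibration), and O-acetylation of the enolate stores it as the regiodefined C9=C10 enol acetate.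

Step 7
Reactants: 11 4-[1-(tert-butyldimethylsilyloxy)-3-(trimethylsilyl)prop-2-yn-1-yl]-3-isopropenyl-2,5,5-trimethylcyclohex-1-en-1-yl acetate
Product: 12 4-[1-hydroxy-3-(trimethylsilyl)prop-2-yn-1-yl]-3-isopropenyl-2,5,5-trimethylcyclohex-1-en-1-yl acetate
Conditions: HF·pyridine, pyridine/THF, 0 °C to rt
Reagents that add atoms: none
Why: Fluoride-mediated cleavage of the O-silyl ether frees the propargylic alcohol, while the enol acetate and the C-silyl group on the alkyne are inert to buffered HF.

Step 8
Reactants: 12 4-[1-hydroxy-3-(trimethylsilyl)prop-2-yn-1-yl]-3-isopropenyl-2,5,5-trimethylcyclohex-1-en-1-yl acetate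
Product: 13 4-[1-(methanesulfonyloxy)-3-(trimethylsilyl)prop-2-yn-1-yl]-3-isopropenyl-2,5,5-trimethylcyclohex-1-en-1-yl acetate
Conditions: MsCl, Et3N, CH2Cl2, −20 °C
Reagents that add atoms: methanesulfonyl chloride, CS(=O)(=O)Cl
Why: Sulfonylation turns the propargylic hydroxyl on C11 into a leaving group that the adjacent alkyne activates for SN2 displacement.

Step 9
Reactants: 13 4-[1-(methanesulfonyloxy)-3-(trimethylsilyl)prop-2-yn-1-yl]-3-isopropenyl-2,5,5-trimethylcyclohex-1-en-1-yl acetate
Product: 15 6-isopropenyl-1,4,4-trimethyl-7-[(trimethylsilyl)ethynyl]bicyclo[3.1.1]heptan-2-one, via lithium enolate 14 (not isolated)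
Conditions: MeLi (2.1 equiv), THF, −78 °C; then DMPU, −78 to 0 °C
Reagents that add atoms: none
Why: Methyllithium cleaves the enol acetate to the C10 lithium enolate, which closes the cyclobutane by intramolecular SN2 alkylation at C11 (4-exo-tet, inversion at C11), the bridging geometry fixing quaternary C10 relative to C5 and excluding O-alkylation, which would need a bridgehead double bond.

Step 10
Reactants: 15 6-isopropenyl-1,4,4-trimethyl-7-[(trimethylsilyl)ethynyl]bicyclo[3.1.1]heptan-2-one
Product: 16 6-isopropenyl-1,4,4-trimethyl-7-[(trimethylsilyl)ethynyl]-2-(trimethylsilyloxy)bicyclo[3.1.1]hept-2-ene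
Conditions: LiN(i-Pr)2, Me3SiCl, THF, −78 °C
Reagents that add atoms: chlorotrimethylsilane, C[Si](C)(C)Cl
Why: Silyl enol ether formation can occur only toward C7 because C10 is quaternary, which sets up the one-carbon ring expansion.

Step 11
Reactants: 16 6-isopropenyl-1,4,4-trimethyl-7-[(trimethylsilyl)ethynyl]-2-(trimethylsilyloxy)bicyclo[3.1.1]hept-2-ene
Product: 17 siloxycyclopropane (CH2 added across C9=C7 of 16)
Conditions: Et2Zn, CH2I2, CH2Cl2, 0 °C
Reagents that add atoms: diiodomethane, ICI
Why: Furukawa-modified Simmons–Smith cyclopropanation adds the future C8 to the electron-rich silyl enol ether in preference to the isopropenyl group and the silylalkyne.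

Step 12
Reactants: 17 siloxycyclopropane (CH2 added across C9=C7 of 16)
Product: 19 7-isopropenyl-1,5,5-trimethyl-8-[(trimethylsilyl)ethynyl]bicyclo[4.1.1]oct-3-en-2-one, via chloro ketone 18 (not isolated)
Conditions: FeCl3, DMF, 0 °C; then NaOAc, MeOH, 65 °C
Reagents that add atoms: none
Why: Oxidative opening of the siloxycyclopropane by FeCl3 followed by dehydrochlorination (Saegusa-type ring expansion) enlarges the three-carbon bridge to the C9(=O)–C8=C7–C6 enone of a bicyclo[4.1.1]octenone.

Step 13
Reactants: 19 7-isopropenyl-1,5,5-trimethyl-8-[(trimethylsilyl)ethynyl]bicyclo[4.1.1]oct-3-en-2-one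
Product: 20 3,4-epoxy-8-ethynyl-7-isopropenyl-1,5,5-trimethylbicyclo[4.1.1]octan-2-one
Conditions: H2O2 (30 %), NaOH, MeOH, 0 °C
Reagents that add atoms: hydrogen peroxide, OO
Why: Nucleophilic (Weitz–Scheffer) epoxidation of the enone, with concurrent base-mediated protodesilylation of the alkyne, prepares the carbonyl transposition, the epoxide face being irrelevant because C7 is oxidised again in step 15.

Step 14
Reactants: 20 3,4-epoxy-8-ethynyl-7-isopropenyl-1,5,5-trimethylbicyclo[4.1.1]octan-2-one
Product: 22 8-ethynyl-7-isopropenyl-1,5,5-trimethylbicyclo[4.1.1]oct-2-en-4-ol, via epoxy hydrazone 21 (not isolated)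
Conditions: N2H4·H2O, AcOH (cat.), MeOH, 0 °C to rt
Reagents that add atoms: none
Why: Wharton transposition of the epoxy ketone, by fragmentation of its hydrazone with loss of N2, moves the oxygen to C7 and the double bond to C8=C9.

Step 15
Reactants: 22 8-ethynyl-7-isopropenyl-1,5,5-trimethylbicyclo[4.1.1]oct-2-en-4-ol
Product: 23 8-ethynyl-7-isopropenyl-1,5,5-trimethylbicyclo[4.1.1]oct-2-en-4-one
Conditions: Dess–Martin periodinane, NaHCO3, CH2Cl2, rt
Reagents that add atoms: none
Why: Dess–Martin oxidation of the allylic alcohol gives the C7 ketone conjugated with C8=C9 and removes the uncontrolled C7 stereocentre.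

Step 16
Reactants: 23 8-ethynyl-7-isopropenyl-1,5,5-trimethylbicyclo[4.1.1]oct-2-en-4-one
Product: 24 8-acetyl-7-isopropenyl-1,5,5-trimethylbicyclo[4.1.1]oct-2-en-4-one
Conditions: (Ph3P)AuCl (2 mol %), AgOTf (2 mol %), 1,4-dioxane/H2O, 60 °C
Reagents that add atoms: water, O
Why: Gold-catalysed Markovnikov hydration of the terminal alkyne turns the C11 substituent into the first acetyl group without touching the enone or the isopropenyl group, which sits on the bridge side of the cyclobutane and cannot reach the alkyne.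

Step 17
Reactants: 24 8-acetyl-7-isopropenyl-1,5,5-trimethylbicyclo[4.1.1]oct-2-en-4-one
Product: 26 meso 7,8-diacetyl-1,5,5-trimethylbicyclo[4.1.1]oct-2-en-4-one, via ozonide 25 (not isolated)
Conditions: O3 (1 equiv), CH2Cl2, −78 °C; then Me2S, −78 °C to rt
Reagents that add atoms: ozone, [O-][O+]=O
Why: Ozonolysis cleaves the electron-rich 1,1-disubstituted alkene much faster than the electron-poor enone double bond and so unveils the second acetyl group under neutral conditions; the material is a mixture of 26 with its C4/C11 epimers, in which the new acetyl group first sits on the bridge side, and it is used as such.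

Step 18
Reactants: 26 meso 7,8-diacetyl-1,5,5-trimethylbicyclo[4.1.1]oct-2-en-4-one
Product: 28 longipina-2,8-diene-1,7-dione, via aldol 27 (not isolated)
Conditions: 9-amino-9-deoxy-epi-quinine (20 mol %), AcOH (60 mol %), toluene, 40 °C
Reagents that add atoms: none
Why: Proposed new method: the primary amine condenses with one acetyl group to the enamine C1=C2, whose C2 adds to the acid-activated C3 carbonyl of the other acetyl group, and the aldol 27 loses water to the C2=C3 enone; the closest known reaction is the chiral primary-amine-catalysed desymmetrising aldol condensation of 4-substituted heptane-2,6-diones to 5-substituted 3-methylcyclohexenones, applied here to a heptane-2,6-dione whose C3 and C5 are tied into a cyclobutane. The six-membered ring C1–C2–C3–C4–C10–C11 closes in the 6-(enolendo)-exo-trig mode across the cyclobutane, which is possible only when both acetyl groups stand on the face away from the C6–C9 bridge. C4, C5, C10 and C11 become stereogenic through the catalyst's choice of which enantiotopic acetyl group acts as the nucleophile (catalyst control; the quinidine-derived pseudo-enantiomer should give the antipode if the sense has to be inverted). Isomers with an acetyl group on the bridge side cannot close and should drain into the reactive isomer through reversible enamine or enol formation at C4 and C11, so that the whole mixture funnels into 28. The C7 ketone is shielded by quaternary C6 and cannot form an enamine, a bridge-side acetyl group could add to it only reversibly because that aldol cannot dehydrate without a bridgehead double bond, and Michael addition to C9 would need a five-membered enolendo closure. The new bridgehead centres cannot epimerise afterwards.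

Step 19
Reactants: 28 longipina-2,8-diene-1,7-dione
Product: 29 1-(tert-butyldimethylsilyloxy)longipina-1,3(15),8-trien-7-one
Conditions: TBSOTf, Et3N, CH2Cl2, 0 °C
Reagents that add atoms: tert-butyldimethylsilyl trifluoromethanesulfonate, CC(C)(C)[Si](C)(C)OS(=O)(=O)C(F)(F)F
Why: Soft enolisation to the silyl dienol ether through the C3 methyl group masks the C1 enone, the only enolisable carbonyl (C11 is a bridgehead and the C7 enone has no acidic hydrogen), so that the next reduction can touch only C7.

Step 20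
Reactants: 29 1-(tert-butyldimethylsilyloxy)longipina-1,3(15),8-trien-7-one
Product: 31 (7R)-7-hydroxylongipina-2,8-dien-1-one, via silyl dienol ether alcohol 30 (not isolated)
Conditions: (S)-1-methyl-3,3-diphenyltetrahydro-1H,3H-pyrrolo[1,2-c][1,3,2]oxazaborole [(S)-Me-CBS] (20 mol %), catecholborane, toluene, −78 °C; then 0.5 M HCl, THF, 0 °C
Reagents that add atoms: none
Why: Corey–Bakshi–Shibata reduction of the C7 enone should deliver hydride from the C11 face with quaternary C6 as the large and vinylic C8 as the small substituent (reagent control, needed because the core is nearly symmetric around C7), giving the (7R)-alcohol with its hydroxyl on the C4 face, and the acidic work-up returns the C1 enone.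

Step 21
Reactants: 31 (7R)-7-hydroxylongipina-2,8-dien-1-one
Product: 32 7,8,9-trihydroxylongipin-2-en-1-one (7-OH on the C4 face; 8-OH and 9-OH on the C11 face)
Conditions: OsO4 (5 mol %), 4-methylmorpholine N-oxide, acetone/H2O, rt
Reagents that add atoms: 4-methylmorpholine N-oxide, C[N+]1([O-])CCOCC1; water, O
Why: Upjohn dihydroxylation of the isolated cis alkene should occur anti to the allylic C7 hydroxyl (substrate control), placing the C8 and C9 hydroxyls on the C11 face, while the electron-poor, hindered C2=C3 enone double bond stays intact.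

Step 22
Reactants: 32 7,8,9-trihydroxylongipin-2-en-1-one (7-OH on the C4 face; 8-OH and 9-OH on the C11 face)
Product: 33 8-acetoxy-7,9-dihydroxylongipin-2-en-1-one
Conditions: Ac2O (1.1 equiv), pyridine, 4-(dimethylamino)pyridine (2 mol %), CH2Cl2, −20 °C
Reagents that add atoms: acetic anhydride, CC(=O)OC(C)=O
Why: Sterically controlled acylation picks the C8 hydroxyl, which lies between two carbinol carbons, over the C7 and C9 hydroxyls, each of which stands next to a quaternary carbon.

Step 23
Reactants: 33 8-acetoxy-7,9-dihydroxylongipin-2-en-1-one; 34 angelic acid (two equivalents enter the product)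
Product: 36 target 8-acetoxy-7,9-bis(angeloyloxy)longipin-2-en-1-one, via mixed anhydride 35 (not isolated)
Conditions: 34 (6 equiv), 2,4,6-trichlorobenzoyl chloride (6 equiv), Et3N, toluene, rt; then 33, 80 °C
Reagents that add atoms: angelic acid (the second equivalent of 34), C/C=C(/C)C(=O)O
Why: Yamaguchi-type esterification through the mixed anhydride, of which one molecule is consumed at O7 and a second at O9, acylates both hindered hydroxyls and is chosen because it should leave the Z double bond of the angeloyl groups intact instead of isomerising it to the tigloyl form.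

Compound list
1 | dimedone (5,5-dimethylcyclohexane-1,3-dione) | CC1(C)CC(=O)CC(=O)C1 | starting material
2 | 2,5,5-trimethylcyclohexane-1,3-dione | CC1C(=O)CC(C)(C)CC1=O | intermediate
3 | 3-isobutoxy-2,5,5-trimethylcyclohex-2-en-1-one | CC1=C(OCC(C)C)CC(C)(C)CC1=O | intermediate
4 | 3-(trimethylsilyl)prop-2-ynal | C[Si](C)(C)C#CC=O | starting material
5 | 6-[1-hydroxy-3-(trimethylsilyl)prop-2-yn-1-yl]-3-isobutoxy-2,5,5-trimethylcyclohex-2-en-1-one (racemic, both diastereomers) | CC1=C(OCC(C)C)CC(C)(C)C(C(O)C#C[Si](C)(C)C)C1=O | intermediate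
6 | tert-butyldimethylsilyl ether of 5 | CC1=C(OCC(C)C)CC(C)(C)C(C(O[Si](C)(C)C(C)(C)C)C#C[Si](C)(C)C)C1=O | intermediate
7 | allylic alcohol from 1,2-reduction of 6 (not isolated) | CC1=C(OCC(C)C)CC(C)(C)C(C(O[Si](C)(C)C(C)(C)C)C#C[Si](C)(C)C)C1O | intermediate
8 | 4-[1-(tert-butyldimethylsilyloxy)-3-(trimethylsilyl)prop-2-yn-1-yl]-2,5,5-trimethylcyclohex-2-en-1-one (C9 ketone, C10=C4, C11 on C5; racemic, both diastereomers) | O=C1CC(C)(C)C(C(O[Si](C)(C)C(C)(C)C)C#C[Si](C)(C)C)C=C1C | intermediate
9 | isopropenylmagnesium bromide | CC(=C)[Mg]Br | starting material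
10 | bromomagnesium enolate from conjugate addition (not isolated) | Br[Mg]OC1=C(C)C(C(C)=C)C(C(O[Si](C)(C)C(C)(C)C)C#C[Si](C)(C)C)C(C)(C)C1 | intermediate
11 | 4-[1-(tert-butyldimethylsilyloxy)-3-(trimethylsilyl)prop-2-yn-1-yl]-3-isopropenyl-2,5,5-trimethylcyclohex-1-en-1-yl acetate (isopropenyl trans to the side chain; racemic) | CC(=O)OC1=C(C)C(C(C)=C)C(C(O[Si](C)(C)C(C)(C)C)C#C[Si](C)(C)C)C(C)(C)C1 | intermediate
12 | 4-[1-hydroxy-3-(trimethylsilyl)prop-2-yn-1-yl]-3-isopropenyl-2,5,5-trimethylcyclohex-1-en-1-yl acetate | CC(=O)OC1=C(C)C(C(C)=C)C(C(O)C#C[Si](C)(C)C)C(C)(C)C1 | intermediate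
13 | methanesulfonate of 12 | CC(=O)OC1=C(C)C(C(C)=C)C(C(OS(C)(=O)=O)C#C[Si](C)(C)C)C(C)(C)C1 | intermediate
14 | lithium enolate from 13 (not isolated) | [Li]OC1=C(C)C(C(C)=C)C(C(OS(C)(=O)=O)C#C[Si](C)(C)C)C(C)(C)C1 | intermediate
15 | 6-isopropenyl-1,4,4-trimethyl-7-[(trimethylsilyl)ethynyl]bicyclo[3.1.1]heptan-2-one (racemic, one enantiomer of the ring-fixed bridgeheads drawn; isopropenyl on the bridge side, C11 as a mixture, neither drawn) | O=C1[C@@]2(C)C(C(C)=C)[C@@H](C(C)(C)C1)C2C#C[Si](C)(C)C | intermediate
16 | 2-trimethylsilyl enol ether of 15 (C9=C7) | C[Si](C)(C)OC=1[C@@]2(C)C(C(C)=C)[C@@H](C(C)(C)C=1)C2C#C[Si](C)(C)C | intermediate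
17 | siloxycyclopropane (CH2 = C8 across C9–C7) | C[Si](C)(C)OC13[C@@]2(C)C(C(C)=C)[C@@H](C(C)(C)C1C3)C2C#C[Si](C)(C)C | intermediate
18 | 4-chloro-7-isopropenyl-1,5,5-trimethyl-8-[(trimethylsilyl)ethynyl]bicyclo[4.1.1]octan-2-one (not isolated) | O=C1[C@@]2(C)C(C(C)=C)[C@@H](C(C)(C)C(Cl)C1)C2C#C[Si](C)(C)C | intermediate
19 | 7-isopropenyl-1,5,5-trimethyl-8-[(trimethylsilyl)ethynyl]bicyclo[4.1.1]oct-3-en-2-one (C9 ketone, C7=C8; racemic) | O=C1[C@@]2(C)C(C(C)=C)[C@@H](C(C)(C)C=C1)C2C#C[Si](C)(C)C | intermediate
20 | 3,4-epoxy-8-ethynyl-7-isopropenyl-1,5,5-trimethylbicyclo[4.1.1]octan-2-one | O=C1[C@@]2(C)C(C(C)=C)[C@@H](C(C)(C)C3OC31)C2C#C | intermediate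
21 | hydrazone of 20 (not isolated) | NN=C1[C@@]2(C)C(C(C)=C)[C@@H](C(C)(C)C3OC31)C2C#C | intermediate
22 | 8-ethynyl-7-isopropenyl-1,5,5-trimethylbicyclo[4.1.1]oct-2-en-4-ol (C7–OH, C8=C9; racemic, both C7 epimers) | OC1C=C[C@@]2(C)C(C(C)=C)[C@@H](C1(C)C)C2C#C | intermediate
23 | 8-ethynyl-7-isopropenyl-1,5,5-trimethylbicyclo[4.1.1]oct-2-en-4-one | O=C1C=C[C@@]2(C)C(C(C)=C)[C@@H](C1(C)C)C2C#C | intermediate
24 | 8-acetyl-7-isopropenyl-1,5,5-trimethylbicyclo[4.1.1]oct-2-en-4-one | O=C1C=C[C@@]2(C)C(C(C)=C)[C@@H](C1(C)C)C2C(C)=O | intermediate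
25 | ozonide of 24 (not isolated) | O=C1C=C[C@@]2(C)C(C3(C)OCOO3)[C@@H](C1(C)C)C2C(C)=O | intermediate
26 | meso 7,8-diacetyl-1,5,5-trimethylbicyclo[4.1.1]oct-2-en-4-one (4,11-diacetyl, C7 ketone, C8=C9; drawn with both acetyl groups on the face away from the C6–C9 bridge, obtained as a mixture with its C4/C11 epimers) | O=C1C=C[C@@]2(C)[C@H](C(C)=O)[C@@H](C1(C)C)[C@@H]2C(C)=O | intermediate
27 | 3-hydroxy-2,3-dihydrolongipin-8-ene-1,7-dione, the aldol (not isolated) | O=C1C=C[C@@]2(C)[C@@H]3C(=O)CC(C)(O)[C@H]2[C@@H]3C1(C)C | intermediate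
28 | longipina-2,8-diene-1,7-dione | O=C1C=C[C@@]2(C)[C@@H]3C(=O)C=C(C)[C@H]2[C@@H]3C1(C)C | intermediate
29 | 1-(tert-butyldimethylsilyloxy)longipina-1,3(15),8-trien-7-one (exocyclic methylene on C3) | O=C1C=C[C@@]2(C)[C@@H]3C(O[Si](C)(C)C(C)(C)C)=CC(=C)[C@H]2[C@@H]3C1(C)C | intermediate
30 | (7R)-7-hydroxy silyl dienol ether (not isolated) | O[C@@H]1C=C[C@@]2(C)[C@@H]3C(O[Si](C)(C)C(C)(C)C)=CC(=C)[C@H]2[C@@H]3C1(C)C | intermediate
31 | (7R)-7-hydroxylongipina-2,8-dien-1-one (OH on the C4 face) | O[C@@H]1C=C[C@@]2(C)[C@@H]3C(=O)C=C(C)[C@H]2[C@@H]3C1(C)C | intermediate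
32 | 7,8,9-trihydroxylongipin-2-en-1-one (7-OH on the C4 face; 8-OH and 9-OH on the C11 face) | O[C@@H]1[C@@H](O)[C@@H](O)[C@@]2(C)[C@@H]3C(=O)C=C(C)[C@H]2[C@@H]3C1(C)C | intermediate
33 | 8-acetoxy-7,9-dihydroxylongipin-2-en-1-one | O[C@@H]1[C@@H](OC(C)=O)[C@@H](O)[C@@]2(C)[C@@H]3C(=O)C=C(C)[C@H]2[C@@H]3C1(C)C | intermediate
34 | angelic acid ((Z)-2-methylbut-2-enoic acid) | C/C=C(/C)C(=O)O | starting material
35 | angelic 2,4,6-trichlorobenzoic anhydride (not isolated) | C/C=C(/C)C(=O)OC(=O)c1c(Cl)cc(Cl)cc1Cl | intermediate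
36 | 8-acetoxy-7,9-bis(angeloyloxy)longipin-2-en-1-one (7-O on the C4 face; 8-O and 9-O on the C11 face) | C/C=C(/C)C(=O)O[C@@H]1[C@@H](OC(C)=O)[C@@H](OC(=O)/C(C)=C\C)[C@@]2(C)[C@@H]3C(=O)C=C(C)[C@H]2[C@@H]3C1(C)C | target

Total step count: 23. Longest linear sequence: 23 steps (1 to 36; 4, 9 and 34 are bought and enter in steps 3, 6 and 23).

Steps most likely to fail

Step 18. The catalyst may not discriminate well enough between the two enantiotopic acetyl groups, or turnover may stall because the strain-building closure or the epimer interconversion at C4/C11 is slower than catalyst decay. The fallback uses known chemistry, sets out from 26 and comes back at 31. A plain intramolecular aldol condensation of the 1,5-diketone with an achiral secondary-amine salt (pyrrolidine, AcOH, toluene, 60 °C) should give racemic longipina-2,8-diene-1,7-dione F1. Silylation as in step 19 gives the racemic silyl dienol ether F2. Reduction as in step 20, which is reagent-controlled at C7 on either enantiomer, gives 30 and the diastereomeric silyl dienol ether alcohol F3. The acidic work-up then gives 31 and the diastereomeric (7R)-alcohol on the antipodal core F4, which are separated by chromatography. 31 continues with step 21, at the cost of half the material.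

Step 9. Elimination of methanesulfonic acid toward the enyne, or proton transfer to the hindered enolate, may outrun the slow four-membered ring closure. The fallback sets out from 11 and comes back at 19. It inverts the order of ring closure and ring expansion, so that the C10–C11 bond is made across a seven-membered ring by a potassium enolate that can form only at C10. MeLi, then aqueous NH4Cl, turns 11 into 4-[1-(tert-butyldimethylsilyloxy)-3-(trimethylsilyl)prop-2-yn-1-yl]-3-isopropenyl-2,5,5-trimethylcyclohexanone F5. Kinetic deprotonation on the CH2 side (LiN(i-Pr)2, Me3SiCl) gives the silyl enol ether F6, and Et2Zn/CH2I2 gives the siloxycyclopropane F7. FeCl3, then NaOAc, leads through the chloro ketone F8 to the cyclohept-2-enone F9. HF·pyridine frees the propargylic alcohol F10, and MsCl/Et3N gives the methanesulfonate F11. KOt-Bu in THF at 0 °C then closes the cyclobutane to 19.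

Step 23. Acetyl migration from O8 to the cis O9 under the basic, warm conditions may precede the slow acylation of the two hindered hydroxyls, or the diacylation may stay incomplete. The fallback sets out from 32 and comes back at 36. Et3SiCl/imidazole at −20 °C silylates the least hindered hydroxyl to the 8-O-triethylsilyl ether F12. Acylation with an excess of 35 as in step 23 gives the 7,9-bis(angeloyl) 8-O-triethylsilyl ether F13. HF·pyridine frees the 7,9-bis(angeloyloxy)-8-hydroxy compound F14, and Ac2O with 4-(dimethylamino)pyridine in pyridine acetylates O8 last to give 36.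

Further compounds
F1 | step 18 | racemic longipina-2,8-diene-1,7-dione | O=C1C=C[C@@]2(C)[C@@H]3C(=O)C=C(C)[C@H]2[C@@H]3C1(C)C.O=C1C=C[C@]2(C)[C@H]3C(=O)C=C(C)[C@@H]2[C@H]3C1(C)C
F2 | step 18 | racemic 1-(tert-butyldimethylsilyloxy)longipina-1,3(15),8-trien-7-one | O=C1C=C[C@@]2(C)[C@@H]3C(O[Si](C)(C)C(C)(C)C)=CC(=C)[C@H]2[C@@H]3C1(C)C.O=C1C=C[C@]2(C)[C@H]3C(O[Si](C)(C)C(C)(C)C)=CC(=C)[C@@H]2[C@H]3C1(C)C
F3 | step 18 | (7R)-7-hydroxy silyl dienol ether on the antipodal core | O[C@@H]1C=C[C@]2(C)[C@H]3C(O[Si](C)(C)C(C)(C)C)=CC(=C)[C@@H]2[C@H]3C1(C)C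
F4 | step 18 | (7R)-7-hydroxylongipina-2,8-dien-1-one on the antipodal core (diastereomer of 31) | O[C@@H]1C=C[C@]2(C)[C@H]3C(=O)C=C(C)[C@@H]2[C@H]3C1(C)C
F5 | step 9 | 4-[1-(tert-butyldimethylsilyloxy)-3-(trimethylsilyl)prop-2-yn-1-yl]-3-isopropenyl-2,5,5-trimethylcyclohexanone | O=C1CC(C)(C)C(C(O[Si](C)(C)C(C)(C)C)C#C[Si](C)(C)C)C(C(C)=C)C1C
F6 | step 9 | kinetic trimethylsilyl enol ether of F5 (C9=C7) | C[Si](C)(C)OC1=CC(C)(C)C(C(O[Si](C)(C)C(C)(C)C)C#C[Si](C)(C)C)C(C(C)=C)C1C
F7 | step 9 | siloxycyclopropane from F6 | C[Si](C)(C)OC12CC1C(C)(C)C(C(O[Si](C)(C)C(C)(C)C)C#C[Si](C)(C)C)C(C(C)=C)C2C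
F8 | step 9 | 3-chlorocycloheptanone from F7 | O=C1CC(Cl)C(C)(C)C(C(O[Si](C)(C)C(C)(C)C)C#C[Si](C)(C)C)C(C(C)=C)C1C
F9 | step 9 | 5-[1-(tert-butyldimethylsilyloxy)-3-(trimethylsilyl)prop-2-yn-1-yl]-6-isopropenyl-4,4,7-trimethylcyclohept-2-en-1-one | O=C1C=CC(C)(C)C(C(O[Si](C)(C)C(C)(C)C)C#C[Si](C)(C)C)C(C(C)=C)C1C
F10 | step 9 | propargylic alcohol from F9 | O=C1C=CC(C)(C)C(C(O)C#C[Si](C)(C)C)C(C(C)=C)C1C
F11 | step 9 | methanesulfonate of F10 | O=C1C=CC(C)(C)C(C(OS(C)(=O)=O)C#C[Si](C)(C)C)C(C(C)=C)C1C
F12 | step 23 | 7,9-dihydroxy-8-(triethylsilyloxy)longipin-2-en-1-one | O[C@@H]1[C@@H](O[Si](CC)(CC)CC)[C@@H](O)[C@@]2(C)[C@@H]3C(=O)C=C(C)[C@H]2[C@@H]3C1(C)C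
F13 | step 23 | 7,9-bis(angeloyloxy)-8-(triethylsilyloxy)longipin-2-en-1-one | C/C=C(/C)C(=O)O[C@@H]1[C@@H](O[Si](CC)(CC)CC)[C@@H](OC(=O)/C(C)=C\C)[C@@]2(C)[C@@H]3C(=O)C=C(C)[C@H]2[C@@H]3C1(C)C
F14 | step 23 | 7,9-bis(angeloyloxy)-8-hydroxylongipin-2-en-1-one | C/C=C(/C)C(=O)O[C@@H]1[C@@H](O)[C@@H](OC(=O)/C(C)=C\C)[C@@]2(C)[C@@H]3C(=O)C=C(C)[C@H]2[C@@H]3C1(C)C
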